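**Retrosynthetic overview**
1. Haterumaimide G ⇒ a C12 aldehyde (2α-chloro-6-oxo bicyclic core) + methyl succinyl (R)-4-benzyloxazolidinone: C12–C13 by boron syn-aldol; the imide ring is closed last by ammonolysis.
2. C12 aldehyde ⇒ bicyclic Diels–Alder adduct: the C11 ester is homologated by one carbon (Wittig), the 2β-oxygen is replaced by chloride with inversion, and the silyl enol ether is hydrolysed to the C6 ketone.
3. Adduct ⇒ ring A 2-silyloxydiene + ethyl buta-2,3-dienoate: one Diels–Alder reaction makes ring B (C7–C8 and C9–C10), the quaternary C10, C9, the exocyclic methylene and the masked C6 ketone.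
4. Enabling feature: ring B is a cyclohexanone whose carbonyl carbon C6 lies between C5 and C7 (retron of a 2-oxydiene C7=C6(O)–C5=C10 anchored in ring A) and whose C8 carries the exocyclic methylene next to C9–C11 (retron of the conjugated π bond of an allenoate, C11 being its ester carbon).
5. Diene ⇒ commercial (4R,6R)-actinol (Mitsunobu inversion, enol triflate, Stille acylation); ring order: ring A bought, ring B by cycloaddition, imide ring last.

Key step: step 5

Remark: the decalin is numbered as in drimanes and labdanes (C4 carries the geminal methyls, C10 the angular methyl, C11 is the carbon on C9, β is the face of the C10 methyl); the exocyclic methylene carbon on C8 is C12 in the drimane names of 8–10 and C17 in the labdane names from 11 on, and (4R,6R)-actinol is assumed to be purchasable.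

**Step 1**
Reactants: 1 (4R,6R)-4-hydroxy-2,2,6-trimethylcyclohexan-1-one
Product: 2 (1S,3R)-3,5,5-trimethyl-4-oxocyclohexyl benzoate
Conditions: PhCO2H, PPh3, DIAD, THF, 0 °C → rt
Reagents that add atoms: benzoic acid, OC(=O)c1ccccc1
Why: Mitsunobu esterification proceeds by SN2 displacement of the oxyphosphonium ion by benzoate, so the carbinol carbon is inverted from R to S (the configuration that the later cycloaddition and chlorination need) and is protected in the same operation.

**Step 2**
Reactants: 2 (1S,3R)-3,5,5-trimethyl-4-oxocyclohexyl benzoate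
Product: 3 (1S)-3,5,5-trimethyl-4-(trifluoromethanesulfonyloxy)cyclohex-3-en-1-yl benzoate
Conditions: KN(SiMe3)2, THF, −78 °C; then PhNTf2, −78 → 0 °C
Reagents that add atoms: N-phenylbis(trifluoromethanesulfonimide), O=S(=O)(N(c1ccccc1)S(=O)(=O)C(F)(F)F)C(F)(F)F
Why: The ketone has a single α-hydrogen, so enolate O-triflation can give only the tetrasubstituted enol triflate; the benzoate has no acidic hydrogen and the old methyl-bearing stereocentre is erased on purpose.

**Step 3**
Reactants: 3 (1S)-3,5,5-trimethyl-4-(trifluoromethanesulfonyloxy)cyclohex-3-en-1-yl benzoate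
Product: 5 (1S)-4-acetyl-3,5,5-trimethylcyclohex-3-en-1-yl benzoate, via ethoxy diene 4 (not isolated)
Conditions: Bu3SnC(OEt)=CH2, Pd(PPh3)4 (5 mol%), LiCl, CuI (10 mol%), dioxane, 90 °C; then 1 M HCl, THF, rt
Reagents that add atoms: tributyl(1-ethoxyvinyl)stannane, CCCC[Sn](CCCC)(CCCC)C(=C)OCC; water, O
Why: Stille coupling of the vinyl triflate (LiCl and CuI assist transmetalation at the hindered tetrasubstituted carbon) installs a masked acetyl group, and dilute acid hydrolyses the 1-ethoxyvinyl ether to the methyl ketone without touching the benzoate.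

**Step 4**
Reactants: 5 (1S)-4-acetyl-3,5,5-trimethylcyclohex-3-en-1-yl benzoate
Product: 6 (1S)-4-[1-(tert-butyldimethylsilyloxy)ethenyl]-3,5,5-trimethylcyclohex-3-en-1-yl benzoate
Conditions: TBSOTf, Et3N, CH2Cl2, 0 °C
Reagents that add atoms: tert-butyldimethylsilyl trifluoromethanesulfonate, CC(C)(C)[Si](C)(C)OS(=O)(=O)C(F)(F)F
Why: Soft enolisation with the silyl triflate and Et3N can remove only an acetyl hydrogen (the other α-carbon has none), which gives the cross-conjugated 2-silyloxydiene.

**Step 5**
Reactants: 6 (1S)-4-[1-(tert-butyldimethylsilyloxy)ethenyl]-3,5,5-trimethylcyclohex-3-en-1-yl benzoate; 7 ethyl buta-2,3-dienoate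
Product: 8 ethyl 2β-benzoyloxy-6-(tert-butyldimethylsilyloxy)drima-5,8(12)-dien-11-oate
Conditions: 7 (1.5 equiv), AlBr3/AlMe3 (10:1, 20 mol%), toluene/CH2Cl2, −40 → −10 °C; then Et3N, aq. NaHCO3
Reagents that add atoms: none
Why: The aluminium Lewis acid binds the ester carbonyl of 7 and its conjugated C2=C3 bond adds across the s-cis 2-silyloxydiene in a concerted but asynchronous [4+2] cycloaddition in which the bond from the diene CH2 terminus (C7) to the sp carbon (C8) runs ahead of the C9–C10 bond. The closest known reaction types are the AlBr3/AlMe3-catalysed Diels–Alder reactions of hindered 2-silyloxydienes that create quaternary carbons and the Lewis-acid Diels–Alder reactions of buta-2,3-dienoates at their 2,3-bond. Ring B closes in the normal [4+2] mode with both new bonds formed on one face of each partner, and the siloxy group makes C7 the nucleophilic terminus so that the ester-bearing carbon meets C10 (para orientation to the oxygen). C10 is controlled by the benzoate on C2 of ring A: axial attack on the half-chair with a pseudo-equatorial benzoate occurs anti to it, because the syn mode would force benzoate, incoming carbon and an axial C4 methyl into a syn-triaxial array. C9 is controlled by the exo position of the ester, which avoids ring A and its C4 methyls and ends cis to the C10 methyl (equatorial, also the stable epimer α to the ester). The step needs periselectivity for the conjugated π bond of the cumulene, which is secured because only this bond is activated by the ester and the orthogonal terminal π bond survives as the exocyclic methylene, while the silyl enol ether formed stores the C6 ketone.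

**Step 6**
Reactants: 8 ethyl 2β-benzoyloxy-6-(tert-butyldimethylsilyloxy)drima-5,8(12)-dien-11-oate
Product: 9 6-(tert-butyldimethylsilyloxy)drima-5,8(12)-diene-2β,11-diol
Conditions: LiAlH4, THF, 0 °C; aq. potassium sodium tartrate work-up (no acid)
Reagents that add atoms: none
Why: LiAlH4 reduces the hindered C11 ester to the primary alcohol and cleaves the benzoate in the same operation, while the silyl enol ether is inert to hydride and keeps C6 masked and C5 trigonal.

**Step 7**
Reactants: 9 6-(tert-butyldimethylsilyloxy)drima-5,8(12)-diene-2β,11-diol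
Product: 10 6-(tert-butyldimethylsilyloxy)-2β-hydroxydrima-5,8(12)-dien-11-al
Conditions: Cu(MeCN)4OTf (5 mol%), 2,2'-bipyridine (5 mol%), TEMPO (5 mol%), N-methylimidazole (10 mol%), air, MeCN, rt
Reagents that add atoms: none
Why: Aerobic copper/TEMPO oxidation turns over only primary alcohols, so C11 should be taken to the aldehyde while the secondary C2 alcohol, the silyl enol ether and the alkene are left alone under these non-acidic conditions; the equatorial aldehyde is the stable C9 epimer.

**Step 8**
Reactants: 10 6-(tert-butyldimethylsilyloxy)-2β-hydroxydrima-5,8(12)-dien-11-al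
Product: 11 6-(tert-butyldimethylsilyloxy)-12-methoxy-13,14,15,16-tetranorlabda-5,8(17),11-trien-2β-ol
Conditions: Ph3P(CH2OMe)Cl (3.5 equiv), KN(SiMe3)2, THF, 0 °C; then 10, −78 → 0 °C
Reagents that add atoms: (methoxymethyl)triphenylphosphonium chloride, COC[P+](c1ccccc1)(c1ccccc1)c1ccccc1.[Cl-]
Why: Wittig reaction of the non-stabilised methoxymethylene ylide with the aldehyde adds C12 as an enol ether (an E/Z mixture is expected and is of no consequence); excess ylide covers the free hydroxyl and C6 is shielded from the ylide as its silyl enol ether.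

**Step 9**
Reactants: 11 6-(tert-butyldimethylsilyloxy)-12-methoxy-13,14,15,16-tetranorlabda-5,8(17),11-trien-2β-ol
Product: 12 2α-chloro-6-(tert-butyldimethylsilyloxy)-12-methoxy-13,14,15,16-tetranorlabda-5,8(17),11-triene
Conditions: PPh3, CCl4, 2,6-lutidine, MeCN, 50 °C
Reagents that add atoms: carbon tetrachloride, ClC(Cl)(Cl)Cl
Why: In the Appel reaction chloride displaces the oxyphosphonium group by SN2 with inversion from the α face, anti to the β-methyl groups on C10 and C4, which converts the 2β-alcohol into the 2α-chloride; the neutral buffered conditions should spare both enol ethers.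

**Step 10**
Reactants: 12 2α-chloro-6-(tert-butyldimethylsilyloxy)-12-methoxy-13,14,15,16-tetranorlabda-5,8(17),11-triene
Product: 13 2α-chloro-6-oxo-13,14,15,16-tetranorlabd-8(17)-en-12-al
Conditions: 1 M HCl, THF, 0 °C → rt
Reagents that add atoms: water, O
Why: Dilute acid hydrolyses the methyl enol ether to the C12 aldehyde and the silyl enol ether to the C6 ketone; with the 2α-chloride in place ring A adopts the chair with the axial C10 methyl, so C5 is protonated from the open α face to give the trans-decalin, which is also the thermodynamic epimer next to the ketone.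

**Step 11**
Reactants: 14 (4R)-4-benzyl-1,3-oxazolidin-2-one
Product: 15 methyl 4-[(4R)-4-benzyl-2-oxo-1,3-oxazolidin-3-yl]-4-oxobutanoate
Conditions: n-BuLi, THF, −78 °C; then MeO2CCH2CH2COCl, −78 → 0 °C
Reagents that add atoms: methyl 4-chloro-4-oxobutanoate, COC(=O)CCC(Cl)=O
Why: N-acylation of the lithiated oxazolidinone occurs at the acid chloride, which is far more electrophilic than the methyl ester.

**Step 12**
Reactants: 15 methyl 4-[(4R)-4-benzyl-2-oxo-1,3-oxazolidin-3-yl]-4-oxobutanoate; 13 2α-chloro-6-oxo-13,14,15,16-tetranorlabd-8(17)-en-12-al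
Product: 17 methyl (12S,13R)-16-[(4R)-4-benzyl-2-oxo-1,3-oxazolidin-3-yl]-2α-chloro-12-hydroxy-6,16-dioxolabd-8(17)-en-15-oate, via boron enolate 16 (not isolated)
Conditions: 15, Bu2BOTf, Et3N, CH2Cl2, −78 → 0 °C; then 13, −78 → 0 °C; pH 7 buffer, MeOH, 30% H2O2, 0 °C
Reagents that add atoms: none
Why: In this Evans syn-aldol reaction Bu2BOTf and Et3N enolise the imide (not the less acidic ester) to the Z boron enolate, which adds to the aldehyde through a chair Zimmerman–Traxler transition state on the enolate face opposite the benzyl group of the (R)-auxiliary, setting C12 (S) and C13 (R) in a syn relationship; the hindered C6 ketone should not compete at −78 °C.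

**Step 13**
Reactants: 17 methyl (12S,13R)-16-[(4R)-4-benzyl-2-oxo-1,3-oxazolidin-3-yl]-2α-chloro-12-hydroxy-6,16-dioxolabd-8(17)-en-15-oate
Product: 19 haterumaimide G, via primary amide 18 (not isolated)
Conditions: NH3 (7 M in MeOH), 0 °C → rt
Reagents that add atoms: ammonia, N
Why: Ammonia cleaves the exocyclic acyl–oxazolidinone bond to the primary amide and frees the auxiliary, and the amide nitrogen then closes 5-exo-trig on the methyl ester to the succinimide (imide formation by ammonolysis), which should leave the secondary chloride, the ketone and the stereocentres untouched.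

**Compound list**
1 | (4R,6R)-4-hydroxy-2,2,6-trimethylcyclohexan-1-one (actinol) | O=C1C(C)(C)C[C@H](O)C[C@H]1C | starting material
2 | (1S,3R)-3,5,5-trimethyl-4-oxocyclohexyl benzoate | O=C1C(C)(C)C[C@@H](OC(=O)c2ccccc2)C[C@H]1C | intermediate
3 | (1S)-3,5,5-trimethyl-4-(trifluoromethanesulfonyloxy)cyclohex-3-en-1-yl benzoate | CC1=C(OS(=O)(=O)C(F)(F)F)C(C)(C)C[C@@H](OC(=O)c2ccccc2)C1 | intermediate
4 | (1S)-4-(1-ethoxyethenyl)-3,5,5-trimethylcyclohex-3-en-1-yl benzoate (ethoxy diene) | CC1=C(C(=C)OCC)C(C)(C)C[C@@H](OC(=O)c2ccccc2)C1 | intermediate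
5 | (1S)-4-acetyl-3,5,5-trimethylcyclohex-3-en-1-yl benzoate | CC1=C(C(C)=O)C(C)(C)C[C@@H](OC(=O)c2ccccc2)C1 | intermediate
6 | (1S)-4-[1-(tert-butyldimethylsilyloxy)ethenyl]-3,5,5-trimethylcyclohex-3-en-1-yl benzoate | CC1=C(C(=C)O[Si](C)(C)C(C)(C)C)C(C)(C)C[C@@H](OC(=O)c2ccccc2)C1 | intermediate
7 | ethyl buta-2,3-dienoate | C=C=CC(=O)OCC | starting material
8 | ethyl 2β-benzoyloxy-6-(tert-butyldimethylsilyloxy)drima-5,8(12)-dien-11-oate (C9 ester β, cis to the C10 methyl) | C=C1CC(O[Si](C)(C)C(C)(C)C)=C2C(C)(C)C[C@@H](OC(=O)c3ccccc3)C[C@]2(C)[C@H]1C(=O)OCC | intermediate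
9 | 6-(tert-butyldimethylsilyloxy)drima-5,8(12)-diene-2β,11-diol | C=C1CC(O[Si](C)(C)C(C)(C)C)=C2C(C)(C)C[C@@H](O)C[C@]2(C)[C@H]1CO | intermediate
10 | 6-(tert-butyldimethylsilyloxy)-2β-hydroxydrima-5,8(12)-dien-11-al | C=C1CC(O[Si](C)(C)C(C)(C)C)=C2C(C)(C)C[C@@H](O)C[C@]2(C)[C@H]1C=O | intermediate
11 | 6-(tert-butyldimethylsilyloxy)-12-methoxy-13,14,15,16-tetranorlabda-5,8(17),11-trien-2β-ol (E isomer drawn; the Z isomer is also expected) | C=C1CC(O[Si](C)(C)C(C)(C)C)=C2C(C)(C)C[C@@H](O)C[C@]2(C)[C@H]1/C=C/OC | intermediate
12 | 2α-chloro-6-(tert-butyldimethylsilyloxy)-12-methoxy-13,14,15,16-tetranorlabda-5,8(17),11-triene (E isomer drawn) | C=C1CC(O[Si](C)(C)C(C)(C)C)=C2C(C)(C)C[C@H](Cl)C[C@]2(C)[C@H]1/C=C/OC | intermediate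
13 | 2α-chloro-6-oxo-13,14,15,16-tetranorlabd-8(17)-en-12-al (5α-H, trans-decalin) | C=C1CC(=O)[C@H]2C(C)(C)C[C@H](Cl)C[C@]2(C)[C@H]1CC=O | intermediate
14 | (4R)-4-benzyl-1,3-oxazolidin-2-one | O=C1N[C@H](Cc2ccccc2)CO1 | starting material
15 | methyl 4-[(4R)-4-benzyl-2-oxo-1,3-oxazolidin-3-yl]-4-oxobutanoate | COC(=O)CCC(=O)N1[C@H](Cc2ccccc2)COC1=O | intermediate
16 | (Z)-dibutylboron enolate of 15 | CCCCB(CCCC)O/C(=C\CC(=O)OC)N1[C@H](Cc2ccccc2)COC1=O | intermediate
17 | methyl (12S,13R)-16-[(4R)-4-benzyl-2-oxo-1,3-oxazolidin-3-yl]-2α-chloro-12-hydroxy-6,16-dioxolabd-8(17)-en-15-oate (syn-aldol adduct) | C=C1CC(=O)[C@H]2C(C)(C)C[C@H](Cl)C[C@]2(C)[C@H]1C[C@H](O)[C@@H](CC(=O)OC)C(=O)N1[C@H](Cc2ccccc2)COC1=O | intermediate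
18 | methyl (12S,13R)-16-amino-2α-chloro-12-hydroxy-6,16-dioxolabd-8(17)-en-15-oate (primary amide) | C=C1CC(=O)[C@H]2C(C)(C)C[C@H](Cl)C[C@]2(C)[C@H]1C[C@H](O)[C@@H](CC(=O)OC)C(N)=O | intermediate
19 | haterumaimide G [(12S,13R)-2α-chloro-12-hydroxy-6-oxolabd-8(17)-ene-15,16-dioic acid imide] | C=C1CC(=O)[C@H]2C(C)(C)C[C@H](Cl)C[C@]2(C)[C@H]1C[C@H](O)[C@H]1CC(=O)NC1=O | target

**Step count and risks**
Total step count: 13. Longest linear sequence: 12 steps (from 1 through steps 1–10, 12 and 13; step 11 makes the side-chain reagent).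

The three steps most likely to fail:

Step 5. The Lewis acid may make bond formation stepwise, so that the cumulene closes through its terminal carbon or adds [2+2] across the silyl enol ether, and attack on the other face of ring A may erode the C10 configuration. The fallback sets out from 6 and replaces the allenoate by a simple trans-enoate with only one reactive π bond. Ethyl (2E)-4-(phenylselanyl)but-2-enoate F1 would be made from commercial ethyl (2E)-4-bromobut-2-enoate with PhSeSePh and NaBH4 in EtOH. The same Lewis-acid Diels–Alder reaction of 6 with it should give ethyl 2β-benzoyloxy-6-(tert-butyldimethylsilyloxy)-12-(phenylselanyl)drim-5-en-11-oate F2. Oxidation with H2O2 (pyridine, CH2Cl2, 0 °C → rt) and syn-elimination of the selenoxide, whose only β-hydrogen is on C8, should then form the exocyclic methylene, and the route is rejoined at 8.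

Step 9. The substitution must pass through the less populated ring A conformer with an axial leaving group, so it may be slow and E2 elimination to a ring A alkene may take over. The fallback sets out from 11 and separates activation from displacement: MsCl and Et3N (CH2Cl2, 0 °C) should give the 2β-methanesulfonate of 11 F3, which is isolated and displaced by LiCl in DMF (60 °C). This is still an SN2 inversion, but at a discrete sulfonate with a small soluble chloride instead of collapse of an oxyphosphonium ion pair. The route is rejoined at 12.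

Step 13. Ammonia may open the oxazolidinone ring instead of cleaving the acyl group, and retro-aldol cleavage or C13 epimerisation may occur during prolonged exposure to base. The fallback sets out from 17 and builds the imide stepwise. LiOH/H2O2 (THF–H2O, 0 °C) should cleave the auxiliary selectively to (12S,13R)-2α-chloro-12-hydroxy-15-methoxy-6,15-dioxolabd-8(17)-en-16-oic acid F4. Coupling with NH4Cl (EDC·HCl, HOBt, iPr2NEt, DMF) should give amide 18, where the route is rejoined; 18 is then closed to 19 with K2CO3 in MeOH.

**Further compounds**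
F1 | step 5 | ethyl (2E)-4-(phenylselanyl)but-2-enoate | CCOC(=O)/C=C/C[Se]c1ccccc1
F2 | step 5 | ethyl 2β-benzoyloxy-6-(tert-butyldimethylsilyloxy)-12-(phenylselanyl)drim-5-en-11-oate (8β-H, 9α-H) | c1ccccc1[Se]C[C@@H]1CC(O[Si](C)(C)C(C)(C)C)=C2C(C)(C)C[C@@H](OC(=O)c3ccccc3)C[C@]2(C)[C@H]1C(=O)OCC
F3 | step 9 | 2β-methanesulfonate of 11 | C=C1CC(O[Si](C)(C)C(C)(C)C)=C2C(C)(C)C[C@@H](OS(C)(=O)=O)C[C@]2(C)[C@H]1/C=C/OC
F4 | step 13 | (12S,13R)-2α-chloro-12-hydroxy-15-methoxy-6,15-dioxolabd-8(17)-en-16-oic acid | C=C1CC(=O)[C@H]2C(C)(C)C[C@H](Cl)C[C@]2(C)[C@H]1C[C@H](O)[C@@H](CC(=O)OC)C(=O)O
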